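**Retrosynthetic overview**
1. No ring is formed. Rings A and B (trans-decalin), C5, C8 (8α-OH), C9, C10 and all twenty terpenoid carbons come from (−)-sclareol 1.
2. Key disconnection, C19–O: C–H hydroxylation of the axial 4β-methyl group of 1 gives triol 2 and makes C4 the fifth ring stereocentre.
3. Ester C–O: the primary 19-OH of 2 is acylated with (E)-4-methoxycinnamic acid 3 to give 4.
4. Diene: the C13 vinyl carbinol of 4 is activated as acetate 5 and eliminated over zerovalent palladium to the 13(16),14-diene of target 6.

Assumption: labdane numbering is used. The SMILES is read as (4S,5R,8R,9R,10S), which is the normal (sclareol) series with 8α-OH, and the ester sits on the axial 4β-CH2 (C19).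

**Step 1**
Reactants: 1 (−)-sclareol
Product: 2 19-hydroxysclareol, (4S,13R)-labd-14-ene-8α,13,19-triol
Conditions: CYP102A1 (P450 BM3) variant "BM3-C19" (0.05 mol %, E. coli lysate), NADP+ (1 mol %), phosphite dehydrogenase, Na2HPO3 (2 equiv), air, K2HPO4/KH2PO4 buffer pH 8.0, 5 vol % DMSO, 25 °C, 20 h
Reagents that add atoms: dioxygen, O=O
Why: Proposed new method: the new catalyst is made by reshaping the pocket of the known CYP102A1 variants that already bind 1 with ring A over the heme and hydroxylate C3β (iterative saturation mutagenesis at residues 75, 78, 82, 87, 263, 328 and 437, with a mass-spectrometric screen for 2); the aim is to roll the decalin by about 60° about its long axis so that the β face, where the axial 4β-methyl C19 is the outermost group of ring A, faces the iron-oxo porphyrin radical cation; hydrogen-atom abstraction from the nearest C–H and fast oxygen rebound then form the C19–O bond, and because only the β (axial) methyl and not the α (equatorial, C18) methyl can reach the oxidant in this pose, prochiral C4 becomes 4S; positioning that overrides the roughly 3 kcal/mol bond-strength handicap of a methyl group is what plant P450 enzymes achieve at the axial C4 methyl of ent-kaurene and β-amyrin, and what evolved CYP102A1 achieves at a methyl group of artemisinin; the closest known reaction type is therefore P450 C–H hydroxylation (abstraction/rebound), which has not yet been shown with selectivity for C19 of a normal labdane.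

**Step 2**
Reactants: 2 19-hydroxysclareol; 3 (E)-4-methoxycinnamic acid
Product: 4 (13R)-8α,13-dihydroxylabd-14-en-19-yl (E)-4-methoxycinnamate
Conditions: 3 (1.3 equiv), N,N'-diisopropylcarbodiimide (1.4 equiv), DMAP (0.5 equiv), CH2Cl2, 0 °C to rt, 16 h
Reagents that add atoms: (E)-4-methoxycinnamic acid 3, COc1ccc(/C=C/C(=O)O)cc1
Why: Steglich esterification, in which the acylpyridinium derived from 3 is captured only by the primary C19–OH because both tertiary alcohols are inert at room temperature; no stereocentre is touched and the E-alkene is kept.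

**Step 3**
Reactants: 4 (13R)-8α,13-dihydroxylabd-14-en-19-yl (E)-4-methoxycinnamate
Product: 5 (13R)-13-acetoxy-8α-hydroxylabd-14-en-19-yl (E)-4-methoxycinnamate
Conditions: Ac2O (1.5 equiv), Et3N (3 equiv), DMAP (0.2 equiv), CH2Cl2, rt, 24 h, stopped when 4 is consumed
Reagents that add atoms: acetic anhydride, CC(=O)OC(C)=O
Why: DMAP-catalysed acyl transfer (Steglich-type acetylation) under kinetic control, in which the open-chain allylic O13 reacts well before ring O8, a tertiary carbinol flanked by the C9 side chain and the geminal C17 methyl; no stereocentre changes.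

**Step 4**
Reactants: 5 (13R)-13-acetoxy-8α-hydroxylabd-14-en-19-yl (E)-4-methoxycinnamate
Product: 6 8α-hydroxylabda-13(16),14-dien-19-yl (E)-4-methoxycinnamate (target)
Conditions: Pd(PPh3)4 (5 mol %), Et3N (3 equiv), THF, 65 °C, 6 h; chromatography on AgNO3-impregnated silica
Reagents that add atoms: none
Why: Tsuji–Trost ionisation followed by elimination of the allylic acetate to a 1,3-diene, in which zerovalent palladium ionises only the allylic C13–OAc bond and the η3-allyl complex loses a proton from the free C16 methyl rather than from C12, whose hydrogens are screened by the decalin, while the neutral, hindered O8 is too poor a nucleophile to close the manoyl oxide ring; C13 becomes sp2 and neither the ring stereocentres nor the E-cinnamate are affected.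

**Compound list**
1 | (−)-sclareol, (13R)-labd-14-ene-8α,13-diol | C=C[C@](C)(O)CC[C@@H]1[C@@]2(C)CCCC(C)(C)[C@@H]2CC[C@@]1(C)O | starting material
2 | 19-hydroxysclareol, (4S,13R)-labd-14-ene-8α,13,19-triol | C=C[C@](C)(O)CC[C@@H]1[C@@]2(C)CCC[C@](C)(CO)[C@@H]2CC[C@@]1(C)O | intermediate
3 | (E)-4-methoxycinnamic acid | COc1ccc(/C=C/C(=O)O)cc1 | starting material
4 | (13R)-8α,13-dihydroxylabd-14-en-19-yl (E)-4-methoxycinnamate | C=C[C@](C)(O)CC[C@@H]1[C@@]2(C)CCC[C@](C)(COC(=O)/C=C/c3ccc(OC)cc3)[C@@H]2CC[C@@]1(C)O | intermediate
5 | (13R)-13-acetoxy-8α-hydroxylabd-14-en-19-yl (E)-4-methoxycinnamate | C=C[C@](C)(OC(C)=O)CC[C@@H]1[C@@]2(C)CCC[C@](C)(COC(=O)/C=C/c3ccc(OC)cc3)[C@@H]2CC[C@@]1(C)O | intermediate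
6 | 8α-hydroxylabda-13(16),14-dien-19-yl (E)-4-methoxycinnamate, (4S,5R,8R,9R,10S) | C=CC(=C)CC[C@@H]1[C@@]2(C)CCC[C@](C)(COC(=O)/C=C/c3ccc(OC)cc3)[C@@H]2CC[C@@]1(C)O | target

**Total step count:** 4. **Longest linear sequence:** 4 (1 → 2 → 4 → 5 → 6).

**Steps most likely to fail**

**Step 1 (the proposed new step).**
- Risks: hydroxylation at C2, C3 or C18 instead of C19, epoxidation of the vinyl group, or over-oxidation of the 19-ol.
- Fallback, from 1 back to 2: regioselectivity is no longer required of the catalyst. Compound 1 is fed to a growing wild-type Cunninghamella culture. This is a known whole-cell oxidation that hydroxylates both ring A methyl groups of sclareol with little discrimination.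
- The extract contains 2 together with its C4 epimer 18-hydroxysclareol F1. The two are separated by silica gel chromatography, where the axial neopentyl 19-ol elutes first. The low cost of 1 pays for the material lost.

**Step 3.**
- Risks: O8 may be acetylated alongside O13, or O13 may react too slowly.
- Fallback, from 4 back to 6: the two tertiary alcohols are told apart by a reaction that only the allylic one can undergo.
- Babler–Dauben oxidative transposition with [C5H5NH][CrO3Cl] in CH2Cl2 moves the oxygen from C13 to C15 and gives (13E)-8α-hydroxy-15-oxolabd-13-en-19-yl 4-methoxycinnamate F2. Any 13Z isomer converges later.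
- Luche reduction (NaBH4, CeCl3·7H2O, MeOH, 0 °C) gives (13E)-8α,15-dihydroxylabd-13-en-19-yl 4-methoxycinnamate F3.
- Ac2O in pyridine at 0 °C acetylates only the new primary hydroxyl and gives (13E)-15-acetoxy-8α-hydroxylabd-13-en-19-yl 4-methoxycinnamate F4.
- Under the conditions of step 4, F4 ionises to the same η3-allyl palladium complex and gives 6.

**Step 4.**
- Risks: the free O8 may close onto the allyl unit to give manoyl oxide-type ethers, and the 12,14-dienes may form alongside the wanted diene.
- Fallback, from 2 back to 6: O8 is capped during the elimination and the cinnamate is attached last.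
- Compound 2 is peracetylated (AcCl, PhNMe2, CH2Cl2, rt) to (13R)-labd-14-ene-8α,13,19-triyl triacetate F5, the fully acylated form in which this type of elimination is best behaved for sclareol esters.
- Pd(PPh3)4 and Et3N in THF at 65 °C give labda-13(16),14-diene-8α,19-diyl diacetate F6.
- LiAlH4 in Et2O at 0 °C removes both acetates to give labda-13(16),14-diene-8α,19-diol F7.
- Steglich esterification of F7 with 3 (N,N'-diisopropylcarbodiimide, DMAP, CH2Cl2) acylates only the primary 19-OH and gives 6.

**Further compounds**
F1 | step 1 | 18-hydroxysclareol, (4R,13R)-labd-14-ene-8α,13,18-triol | C=C[C@](C)(O)CC[C@@H]1[C@@]2(C)CCC[C@@](C)(CO)[C@@H]2CC[C@@]1(C)O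
F2 | step 3 | (13E)-8α-hydroxy-15-oxolabd-13-en-19-yl (E)-4-methoxycinnamate | O=C/C=C(\C)CC[C@@H]1[C@@]2(C)CCC[C@](C)(COC(=O)/C=C/c3ccc(OC)cc3)[C@@H]2CC[C@@]1(C)O
F3 | step 3 | (13E)-8α,15-dihydroxylabd-13-en-19-yl (E)-4-methoxycinnamate | OC/C=C(\C)CC[C@@H]1[C@@]2(C)CCC[C@](C)(COC(=O)/C=C/c3ccc(OC)cc3)[C@@H]2CC[C@@]1(C)O
F4 | step 3 | (13E)-15-acetoxy-8α-hydroxylabd-13-en-19-yl (E)-4-methoxycinnamate | CC(=O)OC/C=C(\C)CC[C@@H]1[C@@]2(C)CCC[C@](C)(COC(=O)/C=C/c3ccc(OC)cc3)[C@@H]2CC[C@@]1(C)O
F5 | step 4 | (13R)-labd-14-ene-8α,13,19-triyl triacetate | C=C[C@](C)(OC(C)=O)CC[C@@H]1[C@@]2(C)CCC[C@](C)(COC(C)=O)[C@@H]2CC[C@@]1(C)OC(C)=O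
F6 | step 4 | labda-13(16),14-diene-8α,19-diyl diacetate | C=CC(=C)CC[C@@H]1[C@@]2(C)CCC[C@](C)(COC(C)=O)[C@@H]2CC[C@@]1(C)OC(C)=O
F7 | step 4 | labda-13(16),14-diene-8α,19-diol | C=CC(=C)CC[C@@H]1[C@@]2(C)CCC[C@](C)(CO)[C@@H]2CC[C@@]1(C)O
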